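A direct plan would lithiate 2,3,5,6-tetramethoxytoluene A1, alkylate it at both ends of 1,14-dibromotetradecane to give the bis-arene A2, oxidise both rings with (NH4)2Ce(NO3)6 to the bis(2,5-dimethoxyquinone) A3, and finish by cleaving one methyl ether per ring. Its weakest steps would be:
- the final mono-demethylation, which would have to remove the OMe next to CH3 in one ring but the OMe next to the chain in the other, although both rings of A3 are identical;
- the double alkylation of a hindered aryllithium by a primary dibromide, where elimination and mono-alkylation would compete;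
- the oxidative demethylation, which would have to give only p-quinones on both rings.

The two ring–chain bonds are made on intact, unprotected hydroxyquinones, each by a reaction that can only occur at the one free ring carbon and that matches the oxygen beside it. In ring B that carbon lies between C–OMe and C=O and accepts a nucleophilic alkyl radical from 15-hydroxypentadecanoic acid; in ring A it lies between C–OH and C=O, is the α-carbon of a vinylogous acid, and condenses with the aldehyde terminus of the chain under hydride transfer. This three-component reductive alkylation joins the two different halves in the last step, fixes the OH/OMe pattern by construction, and removes any late demethylation, organolithium alkylation or statistical pairing.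

Key step: step 9

Remark: the target has no stereocentre; ring A is the ring whose chain carbon lies between C–OH and C=O, ring B the ring whose chain carbon lies between C–OMe and C=O; hydroxyquinones are written as 2-hydroxy-1,4-quinone tautomers.

Step 1
Reactants: 1 2-methoxy-6-methylphenol
Product: 2 2-methoxy-6-methylcyclohexa-2,5-diene-1,4-dione
Conditions: O2 (1 atm), N,N′-bis(salicylidene)ethylenediaminocobalt [Co(salen)] (5 mol %), DMF, 25 °C
Reagents that add atoms: dioxygen, O=O
Why: Cobalt–salen-catalysed aerobic oxidation of a 2,6-disubstituted phenol (salcomine oxidation) oxygenates the free para position and gives the p-quinone.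

Step 2
Reactants: 2 2-methoxy-6-methylcyclohexa-2,5-diene-1,4-dione
Product: 3 5-methoxy-3-methylbenzene-1,2,4-triyl triacetate
Conditions: Ac2O, H2SO4 (cat.), 25–40 °C
Reagents that add atoms: acetic anhydride, CC(=O)OC(C)=O
Why: Thiele–Winter acetoxylation: the C4 carbonyl is deactivated as a vinylogous ester, so acetate should add conjugatively through the C1 carbonyl at C5 (para to OMe, next to CH3) and not at the electron-rich enol-ether carbon C3, and aromatisation with peracetylation follows, in line with the para-directing effect of a quinone methoxy group in this reaction.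

Step 3
Reactants: 3 5-methoxy-3-methylbenzene-1,2,4-triyl triacetate
Product: 5 2-hydroxy-5-methoxy-3-methylcyclohexa-2,5-diene-1,4-dione (ring B monomer), via 5-methoxy-3-methylbenzene-1,2,4-triol 4 (not isolated)
Conditions: HCl (cat.), MeOH, 50 °C, Ar; evaporate; FeCl3·6H2O (2.2 equiv), H2O/EtOAc, 0 °C
Reagents that add atoms: none
Why: Acid methanolysis of the aryl acetates and FeCl3 oxidation of the 1,2,4-triol (the usual completion of a Thiele–Winter sequence) should give the 2-hydroxy-1,4-quinone, with OH next to CH3 and OMe next to the only ring C–H.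

Step 4
Reactants: 5 2-hydroxy-5-methoxy-3-methylcyclohexa-2,5-diene-1,4-dione; 6 15-hydroxypentadecanoic acid (3 equiv)
Product: 8 2-hydroxy-6-(14-hydroxytetradecyl)-5-methoxy-3-methylcyclohexa-2,5-diene-1,4-dione, via 14-hydroxytetradecyl radical 7 (not isolated)
Conditions: AgNO3 (0.3 equiv), (NH4)2S2O8 (3 equiv, slow addition), MeCN/H2O (1:1), 70 °C
Reagents that add atoms: none
Why: Silver-catalysed decarboxylative radical alkylation of a quinone (Jacobsen–Torssell reaction, a reaction type used with ω-functionalised acids on methoxy(methyl)benzoquinones and on 2-hydroxy-1,4-quinones): divalent silver formed by persulfate oxidises the carboxylate, loss of CO2 gives primary radical 7, which adds to C6, the only unsubstituted ring carbon, and re-oxidation restores the quinone, so the chain is placed next to OMe by construction.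

Step 5
Reactants: 8 2-hydroxy-6-(14-hydroxytetradecyl)-5-methoxy-3-methylcyclohexa-2,5-diene-1,4-dione
Product: 9 14-(5-hydroxy-2-methoxy-4-methyl-3,6-dioxocyclohexa-1,4-dien-1-yl)tetradecanal
Conditions: TEMPO (10 mol %), PhI(OAc)2 (1.1 equiv), CH2Cl2, 25 °C
Reagents that add atoms: none
Why: Oxoammonium-mediated (TEMPO/PhI(OAc)2) oxidation of the primary alcohol should stop at the aldehyde under anhydrous conditions; the fully substituted quinone is already at its highest oxidation level and has no ring C–H left to react.

Step 6
Reactants: 10 3-methoxy-2-methylphenol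
Product: 11 2-methoxy-3-methylcyclohexa-2,5-diene-1,4-dione
Conditions: (KSO3)2NO (2.2 equiv), KH2PO4, H2O/acetone, 0–25 °C
Reagents that add atoms: potassium nitrosodisulfonate (Fremy's salt), [K+].[K+].[O]N(S(=O)(=O)[O-])S(=O)(=O)[O-]
Why: Teuber oxidation: Fremy's radical abstracts the phenolic hydrogen, a second equivalent couples at the free para position (next to OMe), and collapse of the adduct gives the p-quinone.

Step 7
Reactants: 11 2-methoxy-3-methylcyclohexa-2,5-diene-1,4-dione
Product: 12 5-methoxy-6-methylbenzene-1,2,4-triyl triacetate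
Conditions: Ac2O, H2SO4 (cat.), 25–40 °C
Reagents that add atoms: acetic anhydride, CC(=O)OC(C)=O
Why: Thiele–Winter acetoxylation: acetate should again enter para to OMe (C5, β to the carbonyl that is not part of the vinylogous ester), here the ring carbon remote from CH3.

Step 8
Reactants: 12 5-methoxy-6-methylbenzene-1,2,4-triyl triacetate
Product: 14 5-hydroxy-2-methoxy-3-methylcyclohexa-2,5-diene-1,4-dione (ring A monomer), via 5-methoxy-6-methylbenzene-1,2,4-triol 13 (not isolated)
Conditions: HCl (cat.), MeOH, 50 °C, Ar; evaporate; FeCl3·6H2O (2.2 equiv), H2O/EtOAc, 0 °C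
Reagents that add atoms: none
Why: Methanolysis of the acetates and FeCl3 oxidation of the triol as in step 3 should give the regioisomeric hydroxyquinone, with OMe next to CH3 and OH next to the only ring C–H.

Step 9
Reactants: 14 5-hydroxy-2-methoxy-3-methylcyclohexa-2,5-diene-1,4-dione (1.1 equiv); 9 14-(5-hydroxy-2-methoxy-4-methyl-3,6-dioxocyclohexa-1,4-dien-1-yl)tetradecanal
Product: 16 2-hydroxy-3-[14-(5-hydroxy-2-methoxy-4-methyl-3,6-dioxocyclohexa-1,4-dien-1-yl)tetradecyl]-5-methoxy-6-methylcyclohexa-2,5-diene-1,4-dione (target, achiral), via alkylidene trione 15 (not isolated)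
Conditions: L-proline (20 mol %), diethyl 2,6-dimethyl-1,4-dihydropyridine-3,5-dicarboxylate (Hantzsch ester, 1.1 equiv), CH2Cl2, 25 °C, Ar; then air, aqueous work-up
Reagents that add atoms: none
Why: Three-component reductive alkylation (Knoevenagel condensation followed by transfer hydrogenation), the reaction type known for cyclic 1,3-diones, 2-hydroxy-1,4-naphthoquinone and 2,5-dihydroxy-1,4-benzoquinone with aldehydes and Hantzsch ester. Proline activates aldehyde 9 as its iminium ion, C6 of 14 (the α-carbon of the vinylogous acid C5(OH)=C6–C1=O) attacks it, and loss of proline gives alkylidene trione 15, whose exocyclic carbon accepts hydride from the Hantzsch ester before tautomerisation restores the hydroxyquinone. No ring is closed and no stereocentre is formed. The step needs alkylation of ring A only, and only once: C6 of 14 is its single enolic C–H, ring B of 9 is fully substituted and has no nucleophilic carbon, and reduction of 15 in situ should forestall Michael addition of a second molecule of 14. The chain therefore ends next to OH in ring A and next to OMe in ring B, and two different quinones are joined without a statistical mixture. Any quinone reduced by the Hantzsch ester should be re-oxidised by air on work-up.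

**Compound list**
1 | 2-methoxy-6-methylphenol | COc1cccc(C)c1O | starting material
2 | 2-methoxy-6-methylcyclohexa-2,5-diene-1,4-dione | COC1=CC(=O)C=C(C)C1=O | intermediate
3 | 5-methoxy-3-methylbenzene-1,2,4-triyl triacetate | CC(=O)Oc1cc(OC)c(OC(C)=O)c(C)c1OC(C)=O | intermediate
4 | 5-methoxy-3-methylbenzene-1,2,4-triol | COc1cc(O)c(O)c(C)c1O | intermediate
5 | 2-hydroxy-5-methoxy-3-methylcyclohexa-2,5-diene-1,4-dione | COC1=CC(=O)C(O)=C(C)C1=O | intermediate
6 | 15-hydroxypentadecanoic acid | OCCCCCCCCCCCCCCC(=O)O | starting material
7 | 14-hydroxytetradecyl radical | [CH2]CCCCCCCCCCCCCO | intermediate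
8 | 2-hydroxy-6-(14-hydroxytetradecyl)-5-methoxy-3-methylcyclohexa-2,5-diene-1,4-dione | COC1=C(CCCCCCCCCCCCCCO)C(=O)C(O)=C(C)C1=O | intermediate
9 | 14-(5-hydroxy-2-methoxy-4-methyl-3,6-dioxocyclohexa-1,4-dien-1-yl)tetradecanal | COC1=C(CCCCCCCCCCCCCC=O)C(=O)C(O)=C(C)C1=O | intermediate
10 | 3-methoxy-2-methylphenol | Cc1c(O)cccc1OC | starting material
11 | 2-methoxy-3-methylcyclohexa-2,5-diene-1,4-dione | COC1=C(C)C(=O)C=CC1=O | intermediate
12 | 5-methoxy-6-methylbenzene-1,2,4-triyl triacetate | CC(=O)Oc1cc(OC(C)=O)c(OC(C)=O)c(C)c1OC | intermediate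
13 | 5-methoxy-6-methylbenzene-1,2,4-triol | COc1c(O)cc(O)c(O)c1C | intermediate
14 | 5-hydroxy-2-methoxy-3-methylcyclohexa-2,5-diene-1,4-dione | COC1=C(C)C(=O)C(O)=CC1=O | intermediate
15 | 3-[14-(5-hydroxy-2-methoxy-4-methyl-3,6-dioxocyclohexa-1,4-dien-1-yl)tetradecylidene]-5-methoxy-6-methylcyclohex-5-ene-1,2,4-trione (alkene geometry not defined) | COC1=C(C)C(=O)C(=O)C(=CCCCCCCCCCCCCCC2=C(OC)C(=O)C(C)=C(O)C2=O)C1=O | intermediate
16 | 2-hydroxy-3-[14-(5-hydroxy-2-methoxy-4-methyl-3,6-dioxocyclohexa-1,4-dien-1-yl)tetradecyl]-5-methoxy-6-methylcyclohexa-2,5-diene-1,4-dione (achiral) | COC1=C(C)C(=O)C(O)=C(CCCCCCCCCCCCCCC2=C(OC)C(=O)C(C)=C(O)C2=O)C1=O | target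

Total step count: 9. Longest linear sequence: 6 (steps 1, 2, 3, 4, 5, 9).

Steps most likely to fail:

Step 9 (reductive union). Hydride transfer from the dihydropyridine to the quinone rings could outrun the condensation, or the alkylidene intermediate could be intercepted by a second molecule of 14 before it is reduced. The fallback sets out from 5 and comes back at 16, replacing the enol-type union by a second radical union. Decarboxylative alkylation of 5 with commercial 16-methoxy-16-oxohexadecanoic acid under AgNO3/(NH4)2S2O8 would give methyl 15-(5-hydroxy-2-methoxy-4-methyl-3,6-dioxocyclohexa-1,4-dien-1-yl)pentadecanoate F1. Lipase hydrolysis (Candida antarctica lipase B, pH 7 buffer) would give 15-(5-hydroxy-2-methoxy-4-methyl-3,6-dioxocyclohexa-1,4-dien-1-yl)pentadecanoic acid F2. A second AgNO3/(NH4)2S2O8 decarboxylation of F2 in the presence of excess 14 would form the ring A–chain bond by radical addition at C6 of 14 (the carbon next to OH, as in the alkylation of 2-hydroxy-1,4-naphthoquinone) and give 16.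

Step 4 (radical alkylation next to OMe). The primary radical could be oxidised or dimerise before it is captured at the carbon beside the donor OMe group, and persulfate could degrade the hydroxyquinone. The fallback sets out from 3 and comes back at 9, using a polar aryl-metal alkylation at the protected hydroquinone level. Methanolysis of 3 under argon to triol 4 and protection with MOMCl/i-Pr2NEt would give 1-methoxy-2,4,5-tris(methoxymethoxy)-3-methylbenzene F3. n-BuLi (THF, 0 °C) would metalate the only ring C–H, flanked by OMe and OCH2OMe, and excess 1,14-dibromotetradecane would give 1-(14-bromotetradecyl)-2-methoxy-3,5,6-tris(methoxymethoxy)-4-methylbenzene F4. Kornblum oxidation (DMSO, NaHCO3, 110 °C) would give 14-[2-methoxy-3,5,6-tris(methoxymethoxy)-4-methylphenyl]tetradecanal F5. Aqueous HCl/THF would remove the three acetal groups to give 14-(2,3,5-trihydroxy-6-methoxy-4-methylphenyl)tetradecanal F6, and FeCl3 oxidation would then return aldehyde 9.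

Step 7 (acetoxylation of 11). Regiocontrol could be lost in the conjugate acetoxylation, because the methoxy group is twisted out of conjugation by the neighbouring methyl group and acetate could also enter at C6. The fallback sets out from 10 and comes back at 14, placing all oxygens by electrophilic substitution. Br2 (2 equiv, AcOH) would brominate 10 at the two positions ortho and para to OH and OMe to give 4,6-dibromo-3-methoxy-2-methylphenol F7. Double hydroxylation catalysed by CuI/1,10-phenanthroline (KOH, DMSO/H2O, 110 °C, Ar) would give triol 13, and FeCl3 oxidation as in step 8 would give 14.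

**Further compounds**
F1 | step 9 | methyl 15-(5-hydroxy-2-methoxy-4-methyl-3,6-dioxocyclohexa-1,4-dien-1-yl)pentadecanoate | COC(=O)CCCCCCCCCCCCCCC1=C(OC)C(=O)C(C)=C(O)C1=O
F2 | step 9 | 15-(5-hydroxy-2-methoxy-4-methyl-3,6-dioxocyclohexa-1,4-dien-1-yl)pentadecanoic acid | OC(=O)CCCCCCCCCCCCCCC1=C(OC)C(=O)C(C)=C(O)C1=O
F3 | step 4 | 1-methoxy-2,4,5-tris(methoxymethoxy)-3-methylbenzene | COCOc1cc(OC)c(OCOC)c(C)c1OCOC
F4 | step 4 | 1-(14-bromotetradecyl)-2-methoxy-3,5,6-tris(methoxymethoxy)-4-methylbenzene | COCOc1c(CCCCCCCCCCCCCCBr)c(OC)c(OCOC)c(C)c1OCOC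
F5 | step 4 | 14-[2-methoxy-3,5,6-tris(methoxymethoxy)-4-methylphenyl]tetradecanal | COCOc1c(CCCCCCCCCCCCCC=O)c(OC)c(OCOC)c(C)c1OCOC
F6 | step 4 | 14-(2,3,5-trihydroxy-6-methoxy-4-methylphenyl)tetradecanal | COc1c(CCCCCCCCCCCCCC=O)c(O)c(O)c(C)c1O
F7 | step 7 | 4,6-dibromo-3-methoxy-2-methylphenol | Cc1c(O)c(Br)cc(Br)c1OC
A1 | direct plan | 1,2,4,5-tetramethoxy-3-methylbenzene (2,3,5,6-tetramethoxytoluene) | COc1cc(OC)c(OC)c(C)c1OC
A2 | direct plan | 1,14-bis(2,3,5,6-tetramethoxy-4-methylphenyl)tetradecane | COc1c(C)c(OC)c(OC)c(CCCCCCCCCCCCCCc2c(OC)c(OC)c(C)c(OC)c2OC)c1OC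
A3 | direct plan | 3,3'-(tetradecane-1,14-diyl)bis(2,5-dimethoxy-6-methylcyclohexa-2,5-diene-1,4-dione) | COC1=C(C)C(=O)C(OC)=C(CCCCCCCCCCCCCCC2=C(OC)C(=O)C(C)=C(OC)C2=O)C1=O
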